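The route rests on cutting the C9–C10 bond of the bridged bicycle. C10 carries four non-hydrogen groups (methyl, the furanone ring oxygen, the C1 ketone and C9) and C9 is a secondary carbinol, so C9(OH)–C10–C1(=O), with C10 and C1 in the 3(2H)-furanone ring, is an aldol array whose enol partner is a flat, aromatic 2-methyl-3-siloxyfuran. One Lewis-acid Mukaiyama aldol step should close the ten-membered carbocycle (C1 to C10), create the quaternary C10 and the C9 carbinol and release the furanone. Its precursor is a C9 aldehyde linked through C8, the cis-fused γ-lactone (C6, C7, C11, C12) and the Z C4=C5 alkene to the siloxyfuran, with the C8 angelate and the C11/C13 chlorohydrin already installed.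

Key step: step 20

Remarks on the chemistry (assumptions and design decisions)
- Locants: C1 is the furanone carbonyl carbon, C2 and C3 its ring alkene (C3 on the ring oxygen), C4 (methyl-bearing) and C5 the Z alkene, C6 the lactone carbinol carbon, C7 the ring-fusion carbon, C8 the angeloyloxy carbon, C9 the carbinol carbon, C10 the methyl-bearing quaternary carbon, C11 the hydroxylated lactone α-carbon, C12 the lactone carbonyl, C13 the chloromethyl carbon. Descriptors in the names use these locants where a systematic name would be unwieldy.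
- Reading of the target: (6S,7S,8S,9R,10R,11R). The lactone is cis-fused (H6 and H7 cis). The C11 hydroxyl is cis to C8 and C5 on the lactone ring, and CH2Cl is cis to H7. The C8 and C9 oxygens are syn.
- The 8,9-syn relationship is the opposite of what open-chain Felkin–Anh addition to an α-oxygenated aldehyde gives. Control of C9 is therefore assigned to the ring-closing geometry (step 20), not to a Felkin argument.
- A reagent adding oxygen to C11 of an α-methylene lactone would approach anti to C8 and give the C11 epimer. The chlorohydrin is therefore set before ring closure, under reagent control, at the allylic-alcohol oxidation level (steps 7 to 10).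
- The angelate is placed on C8 before ring closure, so no C8/C9 diol has to be differentiated on the base-sensitive β-hydroxy ketone.
- The aldehyde is made before the silyl enol ether. Triethylsilyl replaces trimethylsilyl on the furan for robustness and also caps the C11 hydroxyl.
- Assumption: the carbinol centre of the Baylis–Hillman adduct and the lactate-derived C10 centre are inconsequential, because both become sp2 later.

Step 1
Reactants: 1 1,2:5,6-di-O-isopropylidene-D-mannitol
Product: 2 (4R)-2,2-dimethyl-1,3-dioxolane-4-carbaldehyde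
Conditions: NaIO4, sat. aq. NaHCO3, CH2Cl2, 0 °C to rt
Reagents that add atoms: none
Why: Periodate glycol cleavage of the central diol gives two equivalents of the aldehyde, whose stereocentre (the future C8) comes unchanged from the chiral pool.

Step 2
Reactants: 2 (4R)-2,2-dimethyl-1,3-dioxolane-4-carbaldehyde; 3 methyl acrylate
Product: 4 methyl 2-{[(4R)-2,2-dimethyl-1,3-dioxolan-4-yl](hydroxy)methyl}prop-2-enoate (both carbinol epimers)
Conditions: DABCO (0.3 equiv), 1,4-dioxane/H2O (1:1), rt
Reagents that add atoms: none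
Why: Morita–Baylis–Hillman addition of the acrylate to the aldehyde attaches C7, C11, C12 and C13 to the C8–C9 unit; the new carbinol centre is of no consequence because it becomes sp2 in step 3.

Step 3
Reactants: 4 methyl 2-{[(4R)-2,2-dimethyl-1,3-dioxolan-4-yl](hydroxy)methyl}prop-2-enoate
Product: 5 methyl (2Z)-2-(bromomethyl)-3-[(4S)-2,2-dimethyl-1,3-dioxolan-4-yl]prop-2-enoate
Conditions: NBS, Me2S, CH2Cl2, 0 °C to rt
Reagents that add atoms: N-bromosuccinimide, O=C1CCC(=O)N1Br
Why: Corey–Kim-type activation of the hydroxyl and SN2' delivery of bromide convert both carbinol epimers into the single, thermodynamically favoured (Z)-2-(bromomethyl)enoate.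

Step 4
Reactants: 6 but-2-yn-1-ol
Product: 8 (2Z)-3-iodobut-2-en-1-ol, via cyclic alkenylalanate 7 (not isolated)
Conditions: NaAlH2(OCH2CH2OMe)2 (Red-Al), THF, 0 °C to rt; then I2, THF, −78 °C to 0 °C
Reagents that add atoms: iodine, [I][I]
Why: Hydroxyl-directed trans-hydroalumination of the propargylic alcohol places aluminium on the distal alkyne carbon and iodinolysis occurs with retention, which fixes the later Z geometry of C4=C5.

Step 5
Reactants: 8 (2Z)-3-iodobut-2-en-1-ol
Product: 9 (2Z)-3-iodobut-2-enal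
Conditions: MnO2 (activated, excess), CH2Cl2, rt, dark
Reagents that add atoms: none
Why: Allylic oxidation with activated MnO2 is neutral and leaves the Z alkene untouched; the sensitive β-iodoenal is used directly.

Step 6
Reactants: 5 methyl (2Z)-2-(bromomethyl)-3-[(4S)-2,2-dimethyl-1,3-dioxolan-4-yl]prop-2-enoate; 9 (2Z)-3-iodobut-2-enal
Product: 11 methyl (3S,4R,5Z)-3-[(4S)-2,2-dimethyl-1,3-dioxolan-4-yl]-4-hydroxy-6-iodo-2-methylidenehept-5-enoate, via allylindium dibromide 10 (not isolated)
Conditions: In powder, THF/H2O (1:1), rt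
Reagents that add atoms: none
Why: Barbier-type indium allylation through a six-membered chair transition state: the Z-configured allylindium should give the 6,7-syn adduct (the later cis-lactone), and with H8 eclipsing the alkene to avoid 1,3-allylic strain the aldehyde should add to C7 syn to the dioxolane oxygen and anti to its CH2 group, which sets C6 and C7 relative to C8.

Step 7
Reactants: 11 methyl (3S,4R,5Z)-3-[(4S)-2,2-dimethyl-1,3-dioxolan-4-yl]-4-hydroxy-6-iodo-2-methylidenehept-5-enoate
Product: 12 (3S,4R,5Z)-3-[(4S)-2,2-dimethyl-1,3-dioxolan-4-yl]-6-iodo-2-methylidenehept-5-ene-1,4-diol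
Conditions: i-Bu2AlH (4 equiv), CH2Cl2, −78 to 0 °C; aq. potassium sodium tartrate
Reagents that add atoms: none
Why: 1,2-Reduction of the enoate with i-Bu2AlH gives the 2-substituted allylic alcohol required for a reagent-controlled epoxidation and also converts any lactonised material into the same diol.

Step 8
Reactants: 12 (3S,4R,5Z)-3-[(4S)-2,2-dimethyl-1,3-dioxolan-4-yl]-6-iodo-2-methylidenehept-5-ene-1,4-diol
Product: 13 [(2R)-2-{(1S,2R,3Z)-1-[(4S)-2,2-dimethyl-1,3-dioxolan-4-yl]-2-hydroxy-4-iodopent-3-en-1-yl}oxiran-2-yl]methanol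
Conditions: Ti(OiPr)4 (0.3 equiv), D-(−)-diethyl tartrate (0.36 equiv), t-BuOOH (2 equiv, decane), 4 Å molecular sieves, CH2Cl2, −25 °C
Reagents that add atoms: tert-butyl hydroperoxide, CC(C)(C)OO
Why: Sharpless asymmetric epoxidation of the primary 2-substituted allylic alcohol sets C11 under reagent control, the unnatural D-tartrate delivering oxygen to the alkene face that gives the (11R)-epoxide whose C–O bond will be cis to C8 in the lactone; the iodoalkene beside the secondary carbinol is too electron-poor to compete.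

Step 9
Reactants: 13 [(2R)-2-{(1S,2R,3Z)-1-[(4S)-2,2-dimethyl-1,3-dioxolan-4-yl]-2-hydroxy-4-iodopent-3-en-1-yl}oxiran-2-yl]methanol
Product: 15 (3S,6R,7S)-7-[(4S)-2,2-dimethyl-1,3-dioxolan-4-yl]-6-[(1Z)-2-iodoprop-1-en-1-yl]-1,5-dioxaspiro[2.4]heptan-4-one, via spiro-epoxy lactol 14 (not isolated)
Conditions: TEMPO (0.2 equiv), PhI(OAc)2 (2.5 equiv), CH2Cl2, rt
Reagents that add atoms: none
Why: TEMPO-mediated oxidation is selective for the primary alcohol, and the resulting aldehyde is captured by the C6 hydroxyl as a lactol that is oxidised further to the cis-γ-lactone (oxidative lactonisation) without disturbing the epoxide.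

Step 10
Reactants: 15 (3S,6R,7S)-7-[(4S)-2,2-dimethyl-1,3-dioxolan-4-yl]-6-[(1Z)-2-iodoprop-1-en-1-yl]-1,5-dioxaspiro[2.4]heptan-4-one
Product: 17 (3R,4R,5R)-3-(chloromethyl)-4-[(1S)-1,2-dihydroxyethyl]-3-hydroxy-5-[(1Z)-2-iodoprop-1-en-1-yl]oxolan-2-one, via chlorohydrin acetonide 16 (not isolated)
Conditions: conc. aq. HCl (5 equiv), THF, 0 °C to rt
Reagents that add atoms: hydrogen chloride, Cl
Why: Acid-promoted SN2 opening of the spiro-epoxide by chloride at the unhindered methylene C13 keeps the C11–O bond and its configuration, and the same acid then hydrolyses the terminal acetonide.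

Step 11
Reactants: 17 (3R,4R,5R)-3-(chloromethyl)-4-[(1S)-1,2-dihydroxyethyl]-3-hydroxy-5-[(1Z)-2-iodoprop-1-en-1-yl]oxolan-2-one
Product: 18 (3R,4R,5R)-4-[(1S)-2-{[tert-butyl(dimethyl)silyl]oxy}-1-hydroxyethyl]-3-(chloromethyl)-3-hydroxy-5-[(1Z)-2-iodoprop-1-en-1-yl]oxolan-2-one
Conditions: TBSCl (1.05 equiv), imidazole, CH2Cl2, −20 to 0 °C
Reagents that add atoms: tert-butyldimethylsilyl chloride, CC(C)(C)[Si](C)(C)Cl
Why: Steric differentiation allows selective silylation of the primary C9 hydroxyl in the presence of the secondary C8 and tertiary C11 hydroxyls.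

Step 12
Reactants: 18 (3R,4R,5R)-4-[(1S)-2-{[tert-butyl(dimethyl)silyl]oxy}-1-hydroxyethyl]-3-(chloromethyl)-3-hydroxy-5-[(1Z)-2-iodoprop-1-en-1-yl]oxolan-2-one; 19 angelic acid [(2Z)-2-methylbut-2-enoic acid]
Product: 21 (1S)-2-{[tert-butyl(dimethyl)silyl]oxy}-1-[(2R,3S,4R)-4-(chloromethyl)-4-hydroxy-2-[(1Z)-2-iodoprop-1-en-1-yl]-5-oxooxolan-3-yl]ethyl (2Z)-2-methylbut-2-enoate, via angelic 2,4,6-trichlorobenzoic anhydride 20 (not isolated)
Conditions: 19, 2,4,6-trichlorobenzoyl chloride, Et3N, toluene, rt; then 18, toluene, 75 °C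
Reagents that add atoms: none
Why: Yamaguchi esterification through the preformed mixed anhydride without nucleophilic catalyst acylates the secondary C8 hydroxyl only and is the standard way to introduce an angelate without Z to E isomerisation.

Step 13
Reactants: 22 ethyl (S)-lactate
Product: 23 ethyl (2S)-2-{[tert-butyl(dimethyl)silyl]oxy}propanoate
Conditions: TBSCl, imidazole, DMF, rt
Reagents that add atoms: tert-butyldimethylsilyl chloride, CC(C)(C)[Si](C)(C)Cl
Why: Routine silyl protection of the secondary hydroxyl prevents it from quenching the organomagnesium reagents of step 14.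

Step 14
Reactants: 23 ethyl (2S)-2-{[tert-butyl(dimethyl)silyl]oxy}propanoate
Product: 25 (4S)-4-{[tert-butyl(dimethyl)silyl]oxy}pent-1-yn-3-one, via Weinreb amide 24 (not isolated)
Conditions: MeNHOMe·HCl (1.5 equiv), i-PrMgCl (3.0 equiv), THF, −20 °C; then HC≡CMgBr (3 equiv), −20 to 0 °C; aq. NH4Cl
Reagents that add atoms: ethynylmagnesium bromide, C#C[Mg]Br
Why: Weinreb ketone synthesis in one flask: the magnesium amide converts the ester into the N-methoxy-N-methylamide, whose chelated tetrahedral adduct with the alkynyl Grignard reagent collapses to the ynone only on work-up, so over-addition is avoided.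

Step 15
Reactants: 21 C8 angelate vinyl iodide (name as in step 12); 25 (4S)-4-{[tert-butyl(dimethyl)silyl]oxy}pent-1-yn-3-one
Product: 26 (Z)-enynone (6S,7S,8S,10S,11R): 21 in which iodine is replaced by the (4S)-4-{[tert-butyl(dimethyl)silyl]oxy}-3-oxopent-1-yn-1-yl group
Conditions: Pd(PPh3)2Cl2 (5 mol %), CuI (10 mol %), Et3N, THF, rt
Reagents that add atoms: none
Why: Sonogashira coupling of the vinyl iodide with the terminal alkyne forms the C3–C4 bond with retention of the Z alkene geometry under conditions (tertiary amine, room temperature) that spare the chlorohydrin, the lactone and the angelate.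

Step 16
Reactants: 26 (Z)-enynone bearing C9-OTBS and C10-OTBS
Product: 27 dihydroxy enynone (6S,7S,8S,10S,11R): 26 with free C9-OH and C10-OH
Conditions: HF·pyridine, pyridine, THF, 0 °C to rt
Reagents that add atoms: none
Why: Fluoride-mediated cleavage of both silyl ethers under buffered acidic conditions frees the C9 and C10 hydroxyls without base, so acyl migration, epoxide formation and conjugate addition to the ynone are avoided.

Step 17
Reactants: 27 dihydroxy enynone
Product: 28 furanone alcohol (6S,7S,8S,10S,11R): 5-alkenyl-2-methyl-3(2H)-furanone with free C9-OH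
Conditions: Ph3PAuNTf2 (5 mol %), CH2Cl2, rt
Reagents that add atoms: none
Why: Gold-catalysed 5-endo-dig cycloisomerisation of the α'-hydroxy ynone (intramolecular hydroalkoxylation, C10–O onto C3) gives the 2-methyl-3(2H)-furanone; its C10 centre is epimerisable and is erased in step 19.

Step 18
Reactants: 28 furanone alcohol
Product: 29 furanone aldehyde (6S,7S,8S,10S,11R): 28 with C9 oxidised to CHO
Conditions: Dess–Martin periodinane, NaHCO3, CH2Cl2, 0 °C
Reagents that add atoms: none
Why: Buffered Dess–Martin oxidation converts the primary C9 alcohol into the aldehyde under non-basic conditions that should not epimerise the α-acyloxy centre C8 or touch the tertiary alcohol.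

Step 19
Reactants: 29 furanone aldehyde
Product: 30 key-step precursor (6S,7S,8S,11R): C9 aldehyde joined through the angelate-bearing C8 / the cis-γ-lactone carrying C11-OSiEt3 and C13-Cl / the Z C4=C5 alkene to 2-methyl-3-(triethylsiloxy)furan
Conditions: Et3SiOTf (2.4 equiv), Et3N (4 equiv), CH2Cl2 (0.01 M), −78 °C; pentane, filtration under argon, evaporation; used at once
Reagents that add atoms: triethylsilyl trifluoromethanesulfonate, CC[Si](CC)(CC)OS(=O)(=O)C(F)(F)F
Why: Soft enolisation with silyl triflate and amine is fastest at the furanone, because deprotonation of its O-silylated form gives an aromatic furan, so at −78 °C the 3-siloxyfuran forms and the tertiary C11 hydroxyl is capped while the aldehyde is expected to stay intact; triethylsilyl is chosen so that the siloxyfuran survives a non-aqueous work-up.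

Step 20
Reactants: 30 key-step precursor
Product: 31 C11-O-triethylsilyl ether of the target (6S,7S,8S,9R,10R,11R): furanone-bridged ten-membered carbocycle with free C9-OH
Conditions: BF3·OEt2 (2 equiv), CH2Cl2, −78 °C, 30 added slowly to a final 0.001 M; sat. aq. NaHCO3
Reagents that add atoms: none
Why: BF3 binds the aldehyde oxygen and the methyl-bearing furan carbon C10, the enol-ether carbon flanked by the ring oxygen and C1–OSiEt3, attacks C9; the silyl group then leaves the cationic adduct as Et3SiF, which releases the 3(2H)-furanone, and the boron aldolate is hydrolysed on work-up. The closest known reaction is the Lewis-acid Mukaiyama aldol addition of 2-substituted 3-silyloxyfurans to aldehydes giving 2,2-disubstituted 3(2H)-furanones, run here intramolecularly under high dilution. The ten-membered carbocycle (C1 to C10) closes by 10-exo-trig attack on the aldehyde carbon. C10 should be controlled by C6: with H6 eclipsing the Z C4=C5 alkene (1,3-allylic strain) the C7–C8–C9 arm lies on one face of the diene and reaches only the furan face that gives 10R; C9 should be controlled by C8 and the tether, because C8 must sit on the ring-oxygen side of C10 and the BF3-bound oxygen then points away from the ring interior, which gives the 8,9-syn (9R) carbinol. The step needs attack through C10 and not C2 (secured because C2 would require an eight-membered ring and would not give a conjugated furanone), ring closure over oligomerisation (secured by dilution) and an intact C8 centre (secured by non-basic conditions at −78 °C).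

Step 21
Reactants: 31 C11-O-triethylsilyl ether of the target
Product: 32 CNP0272644.1 (6S,7S,8S,9R,10R,11R)
Conditions: HF·pyridine, pyridine, THF, 0 °C
Reagents that add atoms: none
Why: Acidic fluoride cleaves the tertiary triethylsilyl ether without base, so neither retro-aldol opening of the β-hydroxy ketone nor epoxide formation from the chlorohydrin can occur.

Compound list
1 | 1,2:5,6-di-O-isopropylidene-D-mannitol | CC1(C)OC[C@@H](O1)[C@@H](O)[C@H](O)[C@H]1COC(C)(C)O1 | starting material
2 | (4R)-2,2-dimethyl-1,3-dioxolane-4-carbaldehyde [(R)-2,3-O-isopropylideneglyceraldehyde] | O=C[C@H]1COC(C)(C)O1 | intermediate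
3 | methyl acrylate | C=CC(=O)OC | starting material
4 | methyl 2-{[(4R)-2,2-dimethyl-1,3-dioxolan-4-yl](hydroxy)methyl}prop-2-enoate (both carbinol epimers) | C=C(C(=O)OC)C(O)[C@H]1COC(C)(C)O1 | intermediate
5 | methyl (2Z)-2-(bromomethyl)-3-[(4S)-2,2-dimethyl-1,3-dioxolan-4-yl]prop-2-enoate | COC(=O)/C(CBr)=C/[C@H]1COC(C)(C)O1 | intermediate
6 | but-2-yn-1-ol | CC#CCO | starting material
7 | cyclic alkenylalanate: sodium 2,2-bis(2-methoxyethoxy)-3-methyl-2,5-dihydro-1,2-oxaaluminol-2-uide | CC1=CCO[Al-]1(OCCOC)OCCOC.[Na+] | intermediate (not isolated)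
8 | (2Z)-3-iodobut-2-en-1-ol | C/C(I)=C/CO | intermediate
9 | (2Z)-3-iodobut-2-enal | C/C(I)=C/C=O | intermediate
10 | allylindium dibromide: dibromo{(2Z)-3-[(4S)-2,2-dimethyl-1,3-dioxolan-4-yl]-2-(methoxycarbonyl)prop-2-en-1-yl}indium | COC(=O)/C(C[In](Br)Br)=C/[C@H]1COC(C)(C)O1 | intermediate (not isolated)
11 | methyl (3S,4R,5Z)-3-[(4S)-2,2-dimethyl-1,3-dioxolan-4-yl]-4-hydroxy-6-iodo-2-methylidenehept-5-enoate | COC(=O)C(=C)[C@H]([C@H]1COC(C)(C)O1)[C@@H](O)/C=C(/C)I | intermediate
12 | (3S,4R,5Z)-3-[(4S)-2,2-dimethyl-1,3-dioxolan-4-yl]-6-iodo-2-methylidenehept-5-ene-1,4-diol | OCC(=C)[C@H]([C@H]1COC(C)(C)O1)[C@@H](O)/C=C(/C)I | intermediate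
13 | [(2R)-2-{(1S,2R,3Z)-1-[(4S)-2,2-dimethyl-1,3-dioxolan-4-yl]-2-hydroxy-4-iodopent-3-en-1-yl}oxiran-2-yl]methanol | OC[C@@]1(CO1)[C@H]([C@H]2COC(C)(C)O2)[C@@H](O)/C=C(/C)I | intermediate
14 | spiro-epoxy lactol: (3S,6R,7S)-7-[(4S)-2,2-dimethyl-1,3-dioxolan-4-yl]-6-[(1Z)-2-iodoprop-1-en-1-yl]-1,5-dioxaspiro[2.4]heptan-4-ol (both C4 epimers) | OC1O[C@@H](/C=C(/C)I)[C@@H]([C@H]2COC(C)(C)O2)[C@]13CO3 | intermediate (not isolated)
15 | (3S,6R,7S)-7-[(4S)-2,2-dimethyl-1,3-dioxolan-4-yl]-6-[(1Z)-2-iodoprop-1-en-1-yl]-1,5-dioxaspiro[2.4]heptan-4-one | O=C1O[C@@H](/C=C(/C)I)[C@@H]([C@H]2COC(C)(C)O2)[C@]13CO3 | intermediate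
16 | chlorohydrin acetonide: (3R,4S,5R)-3-(chloromethyl)-4-[(4S)-2,2-dimethyl-1,3-dioxolan-4-yl]-3-hydroxy-5-[(1Z)-2-iodoprop-1-en-1-yl]oxolan-2-one | O=C1O[C@@H](/C=C(/C)I)[C@@H]([C@H]2COC(C)(C)O2)[C@]1(O)CCl | intermediate (not isolated)
17 | (3R,4R,5R)-3-(chloromethyl)-4-[(1S)-1,2-dihydroxyethyl]-3-hydroxy-5-[(1Z)-2-iodoprop-1-en-1-yl]oxolan-2-one | O=C1O[C@@H](/C=C(/C)I)[C@@H]([C@H](O)CO)[C@]1(O)CCl | intermediate
18 | (3R,4R,5R)-4-[(1S)-2-{[tert-butyl(dimethyl)silyl]oxy}-1-hydroxyethyl]-3-(chloromethyl)-3-hydroxy-5-[(1Z)-2-iodoprop-1-en-1-yl]oxolan-2-one | O=C1O[C@@H](/C=C(/C)I)[C@@H]([C@H](O)CO[Si](C)(C)C(C)(C)C)[C@]1(O)CCl | intermediate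
19 | angelic acid, (2Z)-2-methylbut-2-enoic acid | C/C=C(/C)C(=O)O | starting material
20 | angelic 2,4,6-trichlorobenzoic anhydride | C/C=C(/C)C(=O)OC(=O)c1c(Cl)cc(Cl)cc1Cl | intermediate (not isolated)
21 | (1S)-2-{[tert-butyl(dimethyl)silyl]oxy}-1-[(2R,3S,4R)-4-(chloromethyl)-4-hydroxy-2-[(1Z)-2-iodoprop-1-en-1-yl]-5-oxooxolan-3-yl]ethyl (2Z)-2-methylbut-2-enoate | O=C1O[C@@H](/C=C(/C)I)[C@@H]([C@H](OC(=O)/C(C)=C\C)CO[Si](C)(C)C(C)(C)C)[C@]1(O)CCl | intermediate
22 | ethyl (S)-lactate | C[C@H](O)C(=O)OCC | starting material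
23 | ethyl (2S)-2-{[tert-butyl(dimethyl)silyl]oxy}propanoate | C[C@H](O[Si](C)(C)C(C)(C)C)C(=O)OCC | intermediate
24 | Weinreb amide: (2S)-2-{[tert-butyl(dimethyl)silyl]oxy}-N-methoxy-N-methylpropanamide | C[C@H](O[Si](C)(C)C(C)(C)C)C(=O)N(C)OC | intermediate (not isolated)
25 | (4S)-4-{[tert-butyl(dimethyl)silyl]oxy}pent-1-yn-3-one | C[C@H](O[Si](C)(C)C(C)(C)C)C(=O)C#C | intermediate
26 | (Z)-enynone (6S,7S,8S,10S,11R): 21 with iodine replaced by the (4S)-4-{[tert-butyl(dimethyl)silyl]oxy}-3-oxopent-1-yn-1-yl group | O=C1O[C@@H](/C=C(/C)C#CC(=O)[C@H](C)O[Si](C)(C)C(C)(C)C)[C@@H]([C@H](OC(=O)/C(C)=C\C)CO[Si](C)(C)C(C)(C)C)[C@]1(O)CCl | intermediate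
27 | dihydroxy enynone (6S,7S,8S,10S,11R): 26 with free C9-OH and C10-OH | O=C1O[C@@H](/C=C(/C)C#CC(=O)[C@H](C)O)[C@@H]([C@H](OC(=O)/C(C)=C\C)CO)[C@]1(O)CCl | intermediate
28 | furanone alcohol (6S,7S,8S,10S,11R): 5-alkenyl-2-methyl-3(2H)-furanone with free C9-OH, C8 angelate and chlorohydrin lactone | O=C1O[C@@H](/C=C(/C)C2=CC(=O)[C@H](C)O2)[C@@H]([C@H](OC(=O)/C(C)=C\C)CO)[C@]1(O)CCl | intermediate
29 | furanone aldehyde (6S,7S,8S,10S,11R): 28 with C9 as CHO | O=C1O[C@@H](/C=C(/C)C2=CC(=O)[C@H](C)O2)[C@@H]([C@H](OC(=O)/C(C)=C\C)C=O)[C@]1(O)CCl | intermediate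
30 | key-step precursor (6S,7S,8S,11R): C9 aldehyde, C8 angelate, cis-γ-lactone with C11-OSiEt3 and C13-Cl, Z C4=C5 alkene, 2-methyl-3-(triethylsiloxy)furan | O=C[C@@H](OC(=O)/C(C)=C\C)[C@H]1[C@](O[Si](CC)(CC)CC)(CCl)C(=O)O[C@H]1/C=C(/C)c1cc(O[Si](CC)(CC)CC)c(C)o1 | intermediate
31 | C11-O-triethylsilyl ether of the target (6S,7S,8S,9R,10R,11R) | C/C=C(/C)C(=O)O[C@H]1[C@@H]2[C@H](/C=C(/C)C3=CC(=O)[C@](C)(O3)[C@@H]1O)OC(=O)[C@@]2(O[Si](CC)(CC)CC)CCl | intermediate
32 | CNP0272644.1 (6S,7S,8S,9R,10R,11R) | C/C=C(/C)C(=O)O[C@H]1[C@@H]2[C@H](/C=C(/C)C3=CC(=O)[C@](C)(O3)[C@@H]1O)OC(=O)[C@@]2(O)CCl | target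

Total step count: 21.
Longest linear sequence: 17 steps (steps 1 to 3, 6 to 12 and 15 to 21, from 1 to 32).

Steps most likely to fail

Step 20. The ring closure may lose to intermolecular aldol addition or to protodesilylation of the siloxyfuran, or the chain may close on the other furan face or present the other aldehyde face, giving the wrong C9/C10 relationship.

Step 6. The aldehyde may add to the other face of the allylindium, so that the C6/C7 pair is inverted relative to C8. The fallback sets out from 9 and uses the other enantiomer of the chiral building block. Commercially available (S)-2,3-O-isopropylideneglyceraldehyde (O=C[C@@H]1COC(C)(C)O1) is taken through the chemistry of steps 2 and 3 to the Baylis–Hillman adduct F1 and the antipodal bromide F2. Indium-mediated coupling of F2 with 9 (allylindium F3) should then give the hydroxy ester F4, which has the required C6 and C7 configurations and is epimeric with 11 at C8 only. F4 is carried through the chemistry of steps 7 to 11: diol F5, epoxy diol F6 (same D-tartrate), lactol F7, epoxy lactone F8, chlorohydrin acetonide F9, triol F10 and primary silyl ether F11. The C8 centre is then corrected in the esterification itself by a Mitsunobu reaction of F11 with angelic acid 19 (PPh3, DIAD, toluene, 0 °C to rt), which proceeds with inversion and comes back to the route at 21.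

Step 19. Silyl triflate and amine may enolise or silylate the α-acyloxy aldehyde (loss of the C8 configuration) or trigger premature intermolecular aldol addition. The fallback sets out from 29 and avoids both amine and silyl triflate. The enol tautomer of the furanone is trapped by neutral silyl transfer from N,O-bis(trimethylsilyl)acetamide (MeCN, rt to 40 °C), which also silylates the C11 hydroxyl and should give the bis(trimethylsilyl) analogue F12 after removal of the volatile acetamides in vacuo. F12 is cyclised under the conditions of step 20 to the trimethylsilyl ether F13. Its tertiary silyl ether is hydrolysed with dilute acid (aq. citric acid, THF), so that the sequence comes back to the route at 32.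

Further compounds
F1 | step 6 | methyl 2-{[(4S)-2,2-dimethyl-1,3-dioxolan-4-yl](hydroxy)methyl}prop-2-enoate (both carbinol epimers) | C=C(C(=O)OC)C(O)[C@@H]1COC(C)(C)O1
F2 | step 6 | methyl (2Z)-2-(bromomethyl)-3-[(4R)-2,2-dimethyl-1,3-dioxolan-4-yl]prop-2-enoate (enantiomer of 5) | COC(=O)/C(CBr)=C/[C@@H]1COC(C)(C)O1
F3 | step 6 | allylindium dibromide from F2 (enantiomer of 10) | COC(=O)/C(C[In](Br)Br)=C/[C@@H]1COC(C)(C)O1
F4 | step 6 | C8 epimer of hydroxy ester 11 | COC(=O)C(=C)[C@H]([C@@H]1COC(C)(C)O1)[C@@H](O)/C=C(/C)I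
F5 | step 6 | C8 epimer of diol 12 | OCC(=C)[C@H]([C@@H]1COC(C)(C)O1)[C@@H](O)/C=C(/C)I
F6 | step 6 | C8 epimer of epoxy diol 13 | OC[C@@]1(CO1)[C@H]([C@@H]2COC(C)(C)O2)[C@@H](O)/C=C(/C)I
F7 | step 6 | C8 epimer of lactol 14 | OC1O[C@@H](/C=C(/C)I)[C@@H]([C@@H]2COC(C)(C)O2)[C@]13CO3
F8 | step 6 | C8 epimer of epoxy lactone 15 | O=C1O[C@@H](/C=C(/C)I)[C@@H]([C@@H]2COC(C)(C)O2)[C@]13CO3
F9 | step 6 | C8 epimer of chlorohydrin acetonide 16 | O=C1O[C@@H](/C=C(/C)I)[C@@H]([C@@H]2COC(C)(C)O2)[C@]1(O)CCl
F10 | step 6 | C8 epimer of triol 17 | O=C1O[C@@H](/C=C(/C)I)[C@@H]([C@@H](O)CO)[C@]1(O)CCl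
F11 | step 6 | C8 epimer of silyl ether 18 | O=C1O[C@@H](/C=C(/C)I)[C@@H]([C@@H](O)CO[Si](C)(C)C(C)(C)C)[C@]1(O)CCl
F12 | step 19 | bis(trimethylsilyl) analogue of 30 (3-(trimethylsiloxy)furan, C11-OSiMe3) | O=C[C@@H](OC(=O)/C(C)=C\C)[C@H]1[C@](O[Si](C)(C)C)(CCl)C(=O)O[C@H]1/C=C(/C)c1cc(O[Si](C)(C)C)c(C)o1
F13 | step 19 | C11-O-trimethylsilyl analogue of 31 | C/C=C(/C)C(=O)O[C@H]1[C@@H]2[C@H](/C=C(/C)C3=CC(=O)[C@](C)(O3)[C@@H]1O)OC(=O)[C@@]2(O[Si](C)(C)C)CCl
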